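**Plan**

- Retrosynthesis: first the N–S bond of a sulfonyl-protected ansa pyrrole; then ring B (the 3-methoxy-2H-pyrrole) at N1–C2(spiro) and C4–C5, together with the spiro C–O bond, giving pyrrole-2-carbonitrile and an open δ-hydroxy α-methoxy enone; then C2–C3 of that enone (δ-lactone + 1-methoxyvinyl metal); then the ansa chain at a C=C (metathesis); then C4–chain (conjugate addition) and C3–pyrrole (Suzuki–Miyaura) back to (S)-parasorbic acid.
- Forward ring order: δ-lactone (RCM) → pyrrolyl lactone → 12-membered ansa ring (RCM, then H2) → lactone opened by 1-methoxyvinyl addition → tetrahydropyran and ring B closed in one flask, the last bond formed being C4–C5.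
- Enabling feature: the spiro carbon is both the anomeric carbon of the tetrahydropyran and C2 of ring B, and it is flanked by C3(OMe)=C4. Its ring-oxygen-stabilized 2-methoxyallyl cation is therefore a C2–C3–C4 partner for the N1≡C5 unit of a nitrile.
- Stereochemistry: C6 from commercial (S)-pent-4-en-2-ol; C4 by cuprate addition anti to the C6 methyl; C3 by equilibration to 3,4-trans; the spiro carbon by axial, anomerically reinforced nitrile capture of a planar cation on which all ring-chain and anomeric isomers of the precursor converge.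

Key step: step 13

Lactone numbering (O1, C2 carbonyl, C3, C4, C5, C6) is kept for the tetrahydropyran atoms throughout; C3' is the β-carbon of the ansa pyrrole next to the lactone-bound carbon.

**Step 1**
Reactants: 1 (S)-pent-4-en-2-ol; 2 acryloyl chloride
Product: 3 (S)-pent-4-en-2-yl acrylate
Conditions: Et3N, DMAP (cat.), CH2Cl2, 0 °C → rt
Reagents that add atoms: none
Why: O-acylation of a secondary alcohol with an acid chloride, which does not touch the stereocentre.

**Step 2**
Reactants: 3 (S)-pent-4-en-2-yl acrylate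
Product: 4 (S)-6-methyl-5,6-dihydro-2H-pyran-2-one
Conditions: second-generation Grubbs catalyst (2 mol %), CH2Cl2 (0.02 M), 40 °C
Reagents that add atoms: none
Why: Ring-closing metathesis of an acrylate with a terminal alkene should give the six-membered α,β-unsaturated lactone with loss of ethene, C6 being untouched.

**Step 3**
Reactants: 4 (S)-6-methyl-5,6-dihydro-2H-pyran-2-one
Product: 6 (S)-3-bromo-6-methyl-5,6-dihydro-2H-pyran-2-one, via dibromolactone 5 (not isolated)
Conditions: Br2, CH2Cl2, 0 °C → rt; then Et3N, 0 °C → rt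
Reagents that add atoms: bromine, BrBr
Why: Bromine addition to the enoate followed by E1cB loss of HBr (removal of the acidic α-H, departure of the β-bromide) is the standard bromination–dehydrobromination route to α-bromo enoates.

**Step 4**
Reactants: 7 1H-pyrrole; 8 pent-4-enoyl chloride
Product: 10 1-(1H-pyrrol-2-yl)pent-4-en-1-one, via pyrrolylmagnesium bromide 9 (not isolated)
Conditions: EtMgBr, Et2O, 0 °C → rt; then 8, toluene, −40 → 0 °C; aq NH4Cl
Reagents that add atoms: none
Why: C-acylation of the pyrrolyl Grignard reagent with an acid chloride should go at C2, the classical entry to 2-acylpyrroles.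

**Step 5**
Reactants: 10 1-(1H-pyrrol-2-yl)pent-4-en-1-one
Product: 11 2-(pent-4-en-1-yl)-1H-pyrrole
Conditions: NaBH4 (excess), i-PrOH, reflux
Reagents that add atoms: none
Why: NaBH4 in refluxing i-PrOH should reduce the 2-acylpyrrole to the 2-alkylpyrrole through the carbinol and its azafulvene, leaving the isolated terminal alkene alone.

**Step 6**
Reactants: 11 2-(pent-4-en-1-yl)-1H-pyrrole
Product: 13 2-(pent-4-en-1-yl)-1-(phenylsulfonyl)-1H-pyrrole, via sodium pyrrolide 12 (not isolated)
Conditions: NaH, DMF, 0 °C; then PhSO2Cl, 0 °C → rt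
Reagents that add atoms: benzenesulfonyl chloride, O=S(=O)(Cl)c1ccccc1
Why: N-sulfonylation of the pyrrolide installs a group that directs the next lithiation and lowers the nucleophilicity of this pyrrole for steps 9 to 13.

**Step 7**
Reactants: 13 2-(pent-4-en-1-yl)-1-(phenylsulfonyl)-1H-pyrrole
Product: 15 2-(pent-4-en-1-yl)-1-(phenylsulfonyl)-5-(4,4,5,5-tetramethyl-1,3,2-dioxaborolan-2-yl)-1H-pyrrole, via lithiopyrrole 14 (not isolated)
Conditions: lithium diisopropylamide, THF, −78 °C; then 2-isopropoxy-4,4,5,5-tetramethyl-1,3,2-dioxaborolane, −78 °C → rt; 1 M HCl to pH 6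
Reagents that add atoms: 2-isopropoxy-4,4,5,5-tetramethyl-1,3,2-dioxaborolane, CC(C)OB1OC(C)(C)C(C)(C)O1
Why: Sulfonyl-directed α-lithiation at the only free α-position (C5) and borate trapping is the standard lithiation–borylation of 1-(phenylsulfonyl)pyrroles.

**Step 8**
Reactants: 6 (S)-3-bromo-6-methyl-5,6-dihydro-2H-pyran-2-one; 15 pyrrolyl pinacol boronate
Product: 16 (S)-6-methyl-3-[5-(pent-4-en-1-yl)-1-(phenylsulfonyl)-1H-pyrrol-2-yl]-5,6-dihydro-2H-pyran-2-one
Conditions: Pd(OAc)2 (5 mol %), SPhos (10 mol %), K3PO4, toluene/H2O (10:1), 60 °C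
Reagents that add atoms: none
Why: Suzuki–Miyaura coupling of an α-bromo enoate with a 2-pyrrolyl boronate joins C3 to the pyrrole, the C6 stereocentre being remote.

**Step 9**
Reactants: 16 α-pyrrolyl unsaturated lactone; 17 but-3-en-1-ylmagnesium bromide
Product: 19 (3S,4S,6S)-4-(but-3-en-1-yl)-6-methyl-3-[5-(pent-4-en-1-yl)-1-(phenylsulfonyl)-1H-pyrrol-2-yl]tetrahydro-2H-pyran-2-one, via silyl ketene acetal 18 (not isolated)
Conditions: CuBr·SMe2 (20 mol %), TMSCl, THF, −78 → −40 °C; 1 M HCl; then DBU (0.2 equiv), CH2Cl2, rt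
Reagents that add atoms: none
Why: Copper-catalysed, TMSCl-accelerated conjugate addition of the Grignard reagent should occur anti to the C6 methyl group on the half-chair (the usual trans-4,6 outcome for 6-substituted 5,6-dihydropyran-2-ones) and set C4 as (S), while protonation and DBU equilibration of the acidic C3–H should give the 3,4-trans (3S) arrangement.

**Step 10**
Reactants: 19 diene lactone
Product: 20 ansa lactone with a CH2CH2CH=CH(CH2)3 bridge from C4 to the pyrrole C5 (E/Z mixture)
Conditions: second-generation Grubbs catalyst (10 mol %), CH2Cl2 (1 mM), 40 °C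
Reagents that add atoms: none
Why: Ring-closing metathesis of two terminal alkenes at high dilution should close the ansa ring (12-membered counted through N) from the gauche, trans-vicinal chains, the alkene geometry being irrelevant.

**Step 11**
Reactants: 20 unsaturated ansa lactone
Product: 21 ansa lactone with a (CH2)7 bridge from C4 to the pyrrole C5
Conditions: H2 (1 atm), Pd/C (10 wt %), EtOAc, rt
Reagents that add atoms: none
Why: Heterogeneous hydrogenation should saturate the disubstituted alkene without touching the N-sulfonylpyrrole or the lactone.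

**Step 12**
Reactants: 21 saturated ansa lactone; 22 methyl vinyl ether
Product: 24 open-chain δ-hydroxy α-methoxy enone (C2 now C(=O)C(OMe)=CH2, former ring oxygen now the free (S)-CH(CH3)OH), via cerium lactolate 23 (not isolated)
Conditions: 22, t-BuLi, THF, −78 → 0 °C; anhydrous CeCl3, THF, −78 °C; then 21, −78 °C; pH 7 phosphate buffer, −78 °C → rt
Reagents that add atoms: none
Why: Single addition of a 1-alkoxyvinyl metal to a lactone stops at the tetrahedral lactolate at −78 °C, and the weakly basic organocerium reagent should add to the carbonyl rather than remove the acidic C3–H.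

**Step 13**
Reactants: 24 δ-hydroxy α-methoxy enone; 25 1H-pyrrole-2-carbonitrile
Product: 29 N-(phenylsulfonyl)premarineosin A, via hemiketal 26 (not isolated), via oxocarbenium triflate 27 (not isolated), via nitrilium triflate 28 (not isolated)
Conditions: 25 (10 equiv), TMSOTf (2.2 equiv), 2,6-di-tert-butyl-4-methylpyridine (1.1 equiv), 4 Å molecular sieves, EtNO2, −78 → −20 °C; then sat. aq NaHCO3
Reagents that add atoms: none
Why: Proposed new method: TMSOTf ionizes hemiketal 26 (formed from 24 by reversible 6-exo-trig attack of the C6 hydroxyl on the ketone) to the ring-oxygen-stabilized 2-methoxyallyl cation 27, the nitrile nitrogen of 25 adds to its anomeric carbon in a reversible Ritter step to give nitrilium ion 28, the enol ether terminus C4 attacks the nitrilium carbon C5, and loss of H+ from C4 leaves the conjugated 3-methoxy-2H-pyrrole. The closest known reaction types are the TMSOTf-promoted formal (3+2) annulation of donor–acceptor cyclopropanes with nitriles, where an oxocarbenium ion is captured by the nitrile and the nitrilium ion is closed by a silyl ketene acetal carbon, and the stepwise (3+2) cycloadditions of oxyallyl cations, where an endocyclic enol carbon closes a five-membered ring onto an onium carbon; uniting the two on a 2-alkoxyallyl oxocarbenium ion is the untested part. Ring B closes 5-endo-dig at the nitrilium carbon with the nucleophilic C3=C4 bond also inside the ring (enolendo), which should be feasible because the nitrilium ion bends toward imidoyl geometry as the bond forms and the closure is strongly exothermic. The one new stereocentre, the spiro carbon, is set by axial attack of the slim nitrile on the half-chair in which the trans ansa bridge holds the C3 pyrrolyl and C4 alkyl groups pseudo-equatorial, which places N axial (anomeric effect, syn to the axial C6 methyl) and gives the (R) configuration; since both anomers of 26 and open-chain 24 pass through the same planar cation 27 and the Ritter addition is reversible, all isomers of the precursor should converge on this epimer. The step needs N-attack at the anomeric carbon rather than at the CH2 terminus of 27, closure by C4 rather than Bischler–Napieralski-type attack of the ansa pyrrole C3' on 28, and no hydration of 28; these should be secured by the higher positive charge at the oxygen-bearing carbon together with the unhindered CH2 nucleophile, by the electron-withdrawing phenylsulfonyl group, and by TMSOTf, which carries off the hydroxyl oxygen as hexamethyldisiloxane.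

**Step 14**
Reactants: 29 N-(phenylsulfonyl)premarineosin A
Product: 30 premarineosin A
Conditions: Bu4NF (1 M in THF, 5 equiv), THF, 60 °C
Reagents that add atoms: none
Why: Fluoride attack at sulfur with the pyrrolide as leaving group is a basic, non-reducing desulfonylation of N-sulfonylpyrroles that should spare the spiro N,O-aminal and the methoxy-azafulvene.

**Compound list**

1 | (S)-pent-4-en-2-ol | C[C@H](O)CC=C | starting material
2 | acryloyl chloride | C=CC(=O)Cl | starting material
3 | (S)-pent-4-en-2-yl acrylate | C=CC(=O)O[C@@H](C)CC=C | intermediate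
4 | (S)-6-methyl-5,6-dihydro-2H-pyran-2-one ((S)-parasorbic acid) | C[C@H]1CC=CC(=O)O1 | intermediate
5 | (6S)-3,4-dibromo-6-methyltetrahydro-2H-pyran-2-one (3,4-trans dibromide, diastereomer mixture, in flask) | C[C@H]1CC(Br)C(Br)C(=O)O1 | intermediate
6 | (S)-3-bromo-6-methyl-5,6-dihydro-2H-pyran-2-one | C[C@H]1CC=C(Br)C(=O)O1 | intermediate
7 | 1H-pyrrole | c1cc[nH]c1 | starting material
8 | pent-4-enoyl chloride | C=CCCC(=O)Cl | starting material
9 | (1H-pyrrol-1-yl)magnesium bromide (in flask) | Br[Mg]n1cccc1 | intermediate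
10 | 1-(1H-pyrrol-2-yl)pent-4-en-1-one | C=CCCC(=O)c1ccc[nH]1 | intermediate
11 | 2-(pent-4-en-1-yl)-1H-pyrrole | C=CCCCc1ccc[nH]1 | intermediate
12 | sodium 2-(pent-4-en-1-yl)pyrrol-1-ide (in flask) | C=CCCCc1ccc[n-]1.[Na+] | intermediate
13 | 2-(pent-4-en-1-yl)-1-(phenylsulfonyl)-1H-pyrrole | C=CCCCc1cccn1S(=O)(=O)c1ccccc1 | intermediate
14 | [5-(pent-4-en-1-yl)-1-(phenylsulfonyl)-1H-pyrrol-2-yl]lithium (in flask) | [Li]c1ccc(CCCC=C)n1S(=O)(=O)c1ccccc1 | intermediate
15 | 2-(pent-4-en-1-yl)-1-(phenylsulfonyl)-5-(4,4,5,5-tetramethyl-1,3,2-dioxaborolan-2-yl)-1H-pyrrole | C=CCCCc1ccc(B2OC(C)(C)C(C)(C)O2)n1S(=O)(=O)c1ccccc1 | intermediate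
16 | (S)-6-methyl-3-[5-(pent-4-en-1-yl)-1-(phenylsulfonyl)-1H-pyrrol-2-yl]-5,6-dihydro-2H-pyran-2-one | C[C@H]1CC=C(c2ccc(CCCC=C)n2S(=O)(=O)c2ccccc2)C(=O)O1 | intermediate
17 | but-3-en-1-ylmagnesium bromide | C=CCC[Mg]Br | starting material
18 | (2S,4S)-4-(but-3-en-1-yl)-2-methyl-5-[5-(pent-4-en-1-yl)-1-(phenylsulfonyl)-1H-pyrrol-2-yl]-6-(trimethylsilyloxy)-3,4-dihydro-2H-pyran (silyl ketene acetal, in flask) | C[Si](C)(C)OC1=C(c2ccc(CCCC=C)n2S(=O)(=O)c2ccccc2)[C@@H](CCC=C)C[C@H](C)O1 | intermediate
19 | (3S,4S,6S)-4-(but-3-en-1-yl)-6-methyl-3-[5-(pent-4-en-1-yl)-1-(phenylsulfonyl)-1H-pyrrol-2-yl]tetrahydro-2H-pyran-2-one | O=C1O[C@@H](C)C[C@H](CCC=C)[C@H]1c1ccc(CCCC=C)n1S(=O)(=O)c1ccccc1 | intermediate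
20 | (3S,4S,6S)-6-methyltetrahydropyran-2-one whose C3 carries C2 of a 1-(phenylsulfonyl)pyrrole and whose C4 is joined to C5 of that pyrrole by a CH2CH2CH=CH(CH2)3 bridge (E/Z mixture) | O=C2O[C@@H](C)C[C@@H]1CCC=CCCCc3ccc(n3S(=O)(=O)c3ccccc3)[C@H]12 | intermediate
21 | the same ansa lactone with a saturated (CH2)7 bridge, (3S,4S,6S) | O=C2O[C@@H](C)C[C@@H]1CCCCCCCc3ccc(n3S(=O)(=O)c3ccccc3)[C@H]12 | intermediate
22 | methyl vinyl ether (methoxyethene) | C=COC | starting material
23 | dichlorocerium alkoxide of the cyclic hemiketal 2-(1-methoxyvinyl)tetrahydropyran-2-ol derived from 21 (tetrahedral adduct, in flask, anomer mixture) | C=C(OC)C2(O[Ce](Cl)Cl)O[C@@H](C)C[C@@H]1CCCCCCCc3ccc(n3S(=O)(=O)c3ccccc3)[C@H]12 | intermediate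
24 | open-chain δ-hydroxy α-methoxy enone: 1-methoxyvinyl ketone at the former C2, free (S)-CH(CH3)OH, C3 and C4 (S,S) as in 21 | O[C@@H](C)C[C@@H]1CCCCCCCc3ccc(n3S(=O)(=O)c3ccccc3)[C@H]1C(=O)C(OC)=C | intermediate
25 | 1H-pyrrole-2-carbonitrile | N#Cc1ccc[nH]1 | starting material
26 | cyclic hemiketal of 24: 2-hydroxy-2-(1-methoxyvinyl)tetrahydropyran (anomer mixture, in flask) | C=C(OC)C2(O)O[C@@H](C)C[C@@H]1CCCCCCCc3ccc(n3S(=O)(=O)c3ccccc3)[C@H]12 | intermediate
27 | cyclic 2-(1-methoxyvinyl)oxocarbenium triflate (2-methoxyallyl cation, in flask) | C=C(OC)C2=[O+][C@@H](C)C[C@@H]1CCCCCCCc3ccc(n3S(=O)(=O)c3ccccc3)[C@H]12.[O-]S(=O)(=O)C(F)(F)F | intermediate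
28 | N-[(2R)-2-(1-methoxyvinyl)tetrahydropyran-2-yl]nitrilium triflate of pyrrole-2-carbonitrile (N axial, in flask) | C=C(OC)[C@]2([N+]#Cc4ccc[nH]4)O[C@@H](C)C[C@@H]1CCCCCCCc3ccc(n3S(=O)(=O)c3ccccc3)[C@H]12.[O-]S(=O)(=O)C(F)(F)F | intermediate
29 | N-(phenylsulfonyl)premarineosin A (sulfonyl on the ansa pyrrole nitrogen; spiro R, C3 S, C4 S, C6 S) | COC1=CC(c2ccc[nH]2)=N[C@]12O[C@@H](C)C[C@@H]1CCCCCCCc3ccc(n3S(=O)(=O)c3ccccc3)[C@H]12 | intermediate
30 | premarineosin A (spiro R, C3 S, C4 S, C6 S) | COC1=CC(c2ccc[nH]2)=N[C@]12O[C@@H](C)C[C@@H]1CCCCCCCc3ccc([nH]3)[C@H]12 | target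

**Step count and risks**

Total steps: 14. Longest linear sequence: 11 (steps 4 to 14, from pyrrole).

Step 13 (Proposed new method). The 5-endo closure of the nitrilium ion may fail, so that the ion is hydrated on work-up or diverted by other π-nucleophiles, or the reversible Ritter addition may lie on the side of the cation and the enol ether may decompose. The fallback keeps the C4–C5 ring closure but makes it a known aldol-type condensation. It sets out from 24: anomeric azidation (TMSN3, TMSOTf cat., CH2Cl2, −40 °C) should give the axial azide F1. Staudinger reduction and acylation (PMe3, THF; then pyrrole-2-carbonyl chloride, Et3N) should give the N-acyl N,O-ketal F2. Mild hydrolysis of the enol ether (aqueous oxalic acid, THF, 0 °C) should give the methyl ketone F3. Potassium tert-butoxide in THF should close ring B by attack of the methyl ketone enolate on the amide carbonyl and loss of water, giving the 1,2-dihydro-3H-pyrrol-3-one F4. O-methylation of this vinylogous amide (MeOTf, 2,6-di-tert-butyl-4-methylpyridine, CH2Cl2) comes back to the route at 29.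

Step 12. The vinyl metal reagent may deprotonate the acidic C3–H instead of adding to the carbonyl (return of lactone, scrambling at C3), or add a second time after collapse of the lactolate. The fallback changes the oxidation level at which the C–C bond is made. It sets out from 21: i-Bu2AlH (CH2Cl2, −78 °C) should give the lactol F5. Excess 1-methoxyvinyllithium (THF, −78 °C) should add to its open hydroxy aldehyde form and give the diol F6 as a mixture of carbinol epimers. MnO2 (CH2Cl2, rt) should oxidize only the allylic carbinol and comes back to the route at 24.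

Step 10. Intermolecular metathesis (oligomers) may outrun ring closure because the N-sulfonyl group crowds the ansa loop, and the terminal double bonds may migrate before closure. The fallback closes the same ring at the pyrrole C5–CH2 bond by an intramolecular B-alkyl Suzuki–Miyaura coupling, which also makes step 11 unnecessary. It sets out from 6: commercial 1-(phenylsulfonyl)pyrrole is lithiated (lithium diisopropylamide, THF, −78 °C) and chlorinated (C2Cl6) to 2-chloro-1-(phenylsulfonyl)-1H-pyrrole F7. A second lithiation at C5 and trapping with the borolane reagent of step 7 should give the chloro boronate F8. Chemoselective coupling of F8 with vinyl bromide 6 (Pd(PPh3)4, Na2CO3, toluene/H2O, 60 °C, the C–Cl bond left intact) should give the chloropyrrolyl unsaturated lactone F9. Hept-6-en-1-ylmagnesium bromide under the conditions of step 9 should give the trans,trans lactone F10. Hydroboration of the terminal alkene with 9-BBN-H (THF, rt) should give the alkylborane F11, which is not isolated. Slow addition of F11 to Pd(OAc)2, SPhos and K3PO4 in THF/H2O at 65 °C should close the ring and comes back to the route at 21.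

**Further compounds**

F1 | step 13 | anomeric azide: (2R)-2-azido-2-(1-methoxyvinyl)tetrahydropyran from 24 (azide axial) | C=C(OC)[C@]2(N=[N+]=[N-])O[C@@H](C)C[C@@H]1CCCCCCCc3ccc(n3S(=O)(=O)c3ccccc3)[C@H]12
F2 | step 13 | N-acyl N,O-ketal: 2-(1-methoxyvinyl)-2-(1H-pyrrole-2-carboxamido)tetrahydropyran | C=C(OC)[C@]2(NC(=O)c4ccc[nH]4)O[C@@H](C)C[C@@H]1CCCCCCCc3ccc(n3S(=O)(=O)c3ccccc3)[C@H]12
F3 | step 13 | methyl ketone: 2-acetyl-2-(1H-pyrrole-2-carboxamido)tetrahydropyran | CC(=O)[C@]2(NC(=O)c4ccc[nH]4)O[C@@H](C)C[C@@H]1CCCCCCCc3ccc(n3S(=O)(=O)c3ccccc3)[C@H]12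
F4 | step 13 | spiro 5-(1H-pyrrol-2-yl)-1,2-dihydro-3H-pyrrol-3-one (O-demethyl form of 29) | O=C1C=C(c2ccc[nH]2)N[C@]12O[C@@H](C)C[C@@H]1CCCCCCCc3ccc(n3S(=O)(=O)c3ccccc3)[C@H]12
F5 | step 12 | lactol from 21 (tetrahydropyran-2-ol, anomer mixture) | OC2O[C@@H](C)C[C@@H]1CCCCCCCc3ccc(n3S(=O)(=O)c3ccccc3)[C@H]12
F6 | step 12 | diol: 2-methoxyallylic carbinol (epimer mixture) with free (S)-CH(CH3)OH | O[C@@H](C)C[C@@H]1CCCCCCCc3ccc(n3S(=O)(=O)c3ccccc3)[C@H]1C(O)C(OC)=C
F7 | step 10 | 2-chloro-1-(phenylsulfonyl)-1H-pyrrole | Clc1cccn1S(=O)(=O)c1ccccc1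
F8 | step 10 | 2-chloro-1-(phenylsulfonyl)-5-(4,4,5,5-tetramethyl-1,3,2-dioxaborolan-2-yl)-1H-pyrrole | Clc1ccc(B2OC(C)(C)C(C)(C)O2)n1S(=O)(=O)c1ccccc1
F9 | step 10 | (S)-3-[5-chloro-1-(phenylsulfonyl)-1H-pyrrol-2-yl]-6-methyl-5,6-dihydro-2H-pyran-2-one | C[C@H]1CC=C(c2ccc(Cl)n2S(=O)(=O)c2ccccc2)C(=O)O1
F10 | step 10 | (3S,4S,6S)-3-[5-chloro-1-(phenylsulfonyl)-1H-pyrrol-2-yl]-4-(hept-6-en-1-yl)-6-methyltetrahydro-2H-pyran-2-one | O=C1O[C@@H](C)C[C@H](CCCCCC=C)[C@H]1c1ccc(Cl)n1S(=O)(=O)c1ccccc1
F11 | step 10 | B-alkyl-9-borabicyclo[3.3.1]nonane from hydroboration of F10 (in flask) | O=C1O[C@@H](C)C[C@H](CCCCCCCB2C3CCCC2CCC3)[C@H]1c1ccc(Cl)n1S(=O)(=O)c1ccccc1
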